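The synthesis depends on making ring C last, inside the macrocycle. Ring C sits in the strained 12-membered ring (C4, C4a, C4b, C5, C6, b1, b6, two CH2, c1, c6, c5) through its meta carbons c1 and c5, a span that a finished flat arene would resist. In one operation a tethered 3-isopropoxy-2-pyrone adds to a 1-(phenylsulfonyl)vinyl group, forging c1–c6 and c4–c5. Expulsion of CO2 and PhSO2H then aromatises ring C and fixes the macrocycle. The precursor 28 is a 2-chloro-3-isopropoxy-7-methoxyphenanthrene with the vinyl sulfone on bay carbon C4 and, on C6, ring B whose ethylene arm ends in the pyron-6-yl group.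

Key step: step 20

**Remarks on the chemistry**
- **Labels.** The phenanthrene is numbered C1 to C10a, with Cl on C2, O on C3, ring B on C6 and OMe on C7. Ring B: b1 is bonded to C6, b2 bears O, b5 bears Cl, b6 bears CH2. Ring C: c1 bears CH2, c4 bears O, c5 is bonded to C4, c6 bears H.
- **Assumption.** The target SMILES carries no stereodescriptor, so the twisted macrocycle is made as a racemate and no axis is controlled.
- **Pyrone source.** A 2-furoate and a 3-hydroxy-2-pyrone are isomers, so an oxidative ring expansion of such an ester would overshoot by two electrons. The pyrone is therefore taken from a sugar lactone that already has the right oxidation level and a CH2O handle on C6.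
- **C4 carbon.** It is brought in through the C3 phenolate, because an electrophile acting on the ether would prefer C8 next to the methoxy group.
- **C6 handle.** It is a bromide that is inert until it is needed.
- **Sulfone.** It travels as its sulfide through all palladium and base steps and is unveiled one step before the cascade.

**Phenanthrene fragment (steps 1 to 9)**

Step 1
Reactants: 1 5-bromo-2-chlorophenol
Product: 2 2-chloro-5-(4,4,5,5-tetramethyl-1,3,2-dioxaborolan-2-yl)phenol
Conditions: B2pin2, Pd(dppf)Cl2 (3 mol %), KOAc, 1,4-dioxane, 90 °C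
Reagents that add atoms: bis(pinacolato)diboron, CC1(C)OB(OC1(C)C)B1OC(C)(C)C(C)(C)O1
Why: Miyaura borylation, in which zerovalent palladium inserts only into the C–Br bond (C–Cl is inert to the dppf catalyst) and acetate-assisted transmetalation from the diboron tolerates the free phenol.

Step 2
Reactants: 3 4-bromo-3-methoxybenzaldehyde
Product: 4 4-bromo-2-iodo-5-methoxybenzaldehyde
Conditions: NIS, CF3CO2H, 25 °C, dark
Reagents that add atoms: N-iodosuccinimide, O=C1CCC(=O)N1I
Why: Electrophilic aromatic iodination directed by the only strong donor, OMe, whose para position is the single open activated site because one ortho carbon carries Br and the other is wedged between OMe and CHO, as in the para halogenation of 3-methoxybenzaldehydes.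

Step 3
Reactants: 2 2-chloro-5-(pinacolboryl)phenol; 4 4-bromo-2-iodo-5-methoxybenzaldehyde
Product: 5 5-bromo-4'-chloro-3'-hydroxy-4-methoxybiphenyl-2-carbaldehyde
Conditions: Pd(PPh3)4 (3 mol %), aq. Na2CO3, DME, 70 °C, 1.0 equiv of 2
Reagents that add atoms: none
Why: Suzuki–Miyaura coupling in which oxidative addition goes to the C–I bond, weaker than C–Br and further activated by the ortho formyl group, so the bromide at the future C6 and the chloride should stay untouched.

Step 4
Reactants: 5 5-bromo-4'-chloro-3'-hydroxy-4-methoxybiphenyl-2-carbaldehyde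
Product: 6 5-bromo-4'-chloro-2-ethynyl-4-methoxybiphenyl-3'-ol
Conditions: dimethyl (1-diazo-2-oxopropyl)phosphonate, K2CO3 (3 equiv), MeOH/THF, 0 °C to rt
Reagents that add atoms: dimethyl (1-diazo-2-oxopropyl)phosphonate, COP(=O)(OC)C(=[N+]=[N-])C(C)=O
Why: Ohira–Bestmann homologation, in which the diazomethylphosphonate anion released by methanolysis olefinates the non-enolisable aldehyde and loss of N2 with a 1,2-hydride shift gives the terminal alkyne under carbonate conditions that the halides and the phenolate tolerate.

Step 5
Reactants: 6 5-bromo-4'-chloro-2-ethynyl-4-methoxybiphenyl-3'-ol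
Product: 7 6-bromo-2-chloro-7-methoxyphenanthren-3-ol
Conditions: PtCl2 (10 mol %), toluene, 80 °C
Reagents that add atoms: none
Why: Platinum-catalysed 6-endo-dig cycloisomerisation (alkyne hydroarylation) of a 2-ethynylbiaryl, in which the activated alkyne is attacked by the ring carbon para to OH, the more nucleophilic and less crowded of the two carbons flanking the biaryl bond, so C10–C10a forms and the oxygen ends up on C3.

Step 6
Reactants: 7 6-bromo-2-chloro-7-methoxyphenanthren-3-ol
Product: 8 6-bromo-2-chloro-3-hydroxy-7-methoxyphenanthrene-4-carbaldehyde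
Conditions: MgCl2, Et3N, (CH2O)n, MeCN, reflux; then 1 M HCl
Reagents that add atoms: paraformaldehyde (as formaldehyde), C=O
Why: Casnati–Skattebøl ortho-formylation, in which formaldehyde is delivered inside the magnesium phenolate chelate so only a carbon ortho to C3–O can react, C2 is blocked by Cl, C4 is a 2-naphthol-type position of high C3–C4 bond order, and the methoxy ring (C8) cannot compete.

Step 7
Reactants: 8 6-bromo-2-chloro-3-hydroxy-7-methoxyphenanthrene-4-carbaldehyde
Product: 9 6-bromo-2-chloro-7-methoxy-3-(propan-2-yloxy)phenanthrene-4-carbaldehyde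
Conditions: 2-iodopropane (excess), K2CO3, DMF, 60 °C
Reagents that add atoms: 2-iodopropane, CC(C)I
Why: Williamson etherification of an acidic phenol whose two ortho positions are occupied, so O-alkylation by the excess secondary iodide is the only productive pathway.

Step 8
Reactants: 9 6-bromo-2-chloro-7-methoxy-3-(propan-2-yloxy)phenanthrene-4-carbaldehyde
Product: 10 6-bromo-2-chloro-4-ethynyl-7-methoxy-3-(propan-2-yloxy)phenanthrene
Conditions: dimethyl (1-diazo-2-oxopropyl)phosphonate, K2CO3, MeOH/THF, rt
Reagents that add atoms: dimethyl (1-diazo-2-oxopropyl)phosphonate, COP(=O)(OC)C(=[N+]=[N-])C(C)=O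
Why: Ohira–Bestmann homologation, which works on doubly ortho-substituted, non-enolisable aryl aldehydes and replaces the crowded formyl group by a slim sp carbon chain in the bay.

Step 9
Reactants: 10 6-bromo-2-chloro-4-ethynyl-7-methoxy-3-(propan-2-yloxy)phenanthrene
Product: 11 6-bromo-2-chloro-7-methoxy-4-[1-(phenylsulfanyl)ethenyl]-3-(propan-2-yloxy)phenanthrene
Conditions: PhSH, Pd(OAc)2 (5 mol %), γ-terpinene, THF, 45 °C, dark
Reagents that add atoms: thiophenol, Sc1ccccc1
Why: Palladium-catalysed Markovnikov hydrothiolation, in which the palladium thiolate adds across the terminal alkyne with sulfur on the internal carbon and PhSH protonates the vinyl–palladium bond, while darkness and the radical trap suppress the anti-Markovnikov chain and divalent palladium leaves C–Br and C–Cl alone.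

**Ring B and pyrone fragment (steps 10 to 17)**

Step 10
Reactants: 12 2-bromo-3-hydroxybenzaldehyde
Product: 13 2-bromo-3-(propan-2-yloxy)benzaldehyde
Conditions: 2-bromopropane, K2CO3, DMF, 60 °C
Reagents that add atoms: 2-bromopropane, CC(C)Br
Why: Williamson etherification of a phenol, installing the group that will later be removed without loss of the C7 methyl ether.

Step 11
Reactants: 13 2-bromo-3-(propan-2-yloxy)benzaldehyde
Product: 14 2-bromo-6-chloro-3-(propan-2-yloxy)benzaldehyde
Conditions: NCS, CF3CO2H/MeCN, 50 °C
Reagents that add atoms: N-chlorosuccinimide, O=C1CCC(=O)N1Cl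
Why: Electrophilic aromatic chlorination governed by the isopropoxy group, whose para carbon (the future b5) is favoured over the single free ortho carbon by the bulk of the ether, in line with the para halogenation of 3-alkoxybenzaldehydes.

Step 12
Reactants: 15 D-glucono-1,5-lactone
Product: 18 3-acetoxy-6-(acetoxymethyl)-2H-pyran-2-one, via gluconolactone tetraacetate 16 (not isolated), via enonolactone triacetate 17 (not isolated)
Conditions: Ac2O, pyridine, 80 °C
Reagents that add atoms: acetic anhydride, CC(=O)OC(C)=O
Why: Peracetylation followed by two base-induced β-eliminations of acetic acid (H-2/OAc-3, then OAc-4/H-5), the known conversion of acylated aldono-1,5-lactones into 3-acyloxy-2-pyrones, driven by the conjugated pyrone and erasing all four stereocentres.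

Step 13
Reactants: 18 3-acetoxy-6-(acetoxymethyl)-2H-pyran-2-one
Product: 19 3-hydroxy-6-(hydroxymethyl)-2H-pyran-2-one
Conditions: HCl (1.25 M in MeOH), rt
Reagents that add atoms: none
Why: Acid-catalysed transesterification removes the enol acetate and the primary acetate, and acid is chosen because the 2-pyrone lactone is stable to it whereas alkoxide could open the ring.

Step 14
Reactants: 19 3-hydroxy-6-(hydroxymethyl)-2H-pyran-2-one
Product: 20 6-(hydroxymethyl)-3-(propan-2-yloxy)-2H-pyran-2-one
Conditions: 2-iodopropane, K2CO3 (1.1 equiv), DMF, 50 °C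
Reagents that add atoms: 2-iodopropane, CC(C)I
Why: Chemoselective Williamson etherification, since carbonate ionises only the acidic enolic 3-OH and not the primary alcohol, the way enolic hydroxypyrones such as kojic acid are selectively etherified.

Step 15
Reactants: 20 6-(hydroxymethyl)-3-(propan-2-yloxy)-2H-pyran-2-one
Product: 21 {[6-oxo-5-(propan-2-yloxy)-6H-pyran-2-yl]methyl}triphenylphosphonium bromide
Conditions: Ph3P·HBr, MeCN, 80 °C
Reagents that add atoms: triphenylphosphine hydrobromide, [Br-].c1ccc(cc1)[PH+](c1ccccc1)c1ccccc1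
Why: Direct conversion of an activated alcohol into its phosphonium salt, in which loss of water is helped by vinylogous donation from the 3-isopropoxy group through the pyrone diene (a 4-alkoxybenzyl-like situation) and PPh3 captures the electrophilic CH2 carbon.

Step 16
Reactants: 21 pyronylmethyl phosphonium bromide; 14 2-bromo-6-chloro-3-(propan-2-yloxy)benzaldehyde
Product: 23 6-[(E)-2-(2-bromo-6-chloro-3-isopropoxyphenyl)ethenyl]-3-isopropoxy-2H-pyran-2-one, via pyronylmethylene phosphorane 22 (not isolated)
Conditions: K2CO3, 18-crown-6 (cat.), CH2Cl2, 40 °C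
Reagents that add atoms: none
Why: Wittig olefination under solid–liquid carbonate conditions, in which the pyrone-stabilised ylide forms without a soluble strong base that could open the lactone and condenses with the electrophilic 2,6-dihalogenated aldehyde, the alkene geometry (E expected) being irrelevant because the double bond is saturated next.

Step 17
Reactants: 23 6-[(E)-2-(2-bromo-6-chloro-3-isopropoxyphenyl)ethenyl]-3-isopropoxy-2H-pyran-2-one
Product: 24 6-[2-(2-bromo-6-chloro-3-isopropoxyphenyl)ethyl]-3-isopropoxy-2H-pyran-2-one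
Conditions: TsNHNH2 (excess), NaOAc, DME/H2O, reflux
Reagents that add atoms: none
Why: Diimide reduction, whose concerted syn delivery of two hydrogens saturates the disubstituted exocyclic alkene but touches neither the C–Br and C–Cl bonds, which catalytic hydrogenation would endanger, nor the trisubstituted lactone-conjugated double bonds of the pyrone.

**Union, cascade and deprotection (steps 18 to 21)**

Step 18
Reactants: 11 phenanthrenyl bromide with the 1-(phenylsulfanyl)ethenyl group; 24 ring B bromide with the pyrone arm
Product: 26 seco pyrone vinyl sulfide, via phenanthren-6-yl pinacol boronate 25 (not isolated)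
Conditions: 11, B2pin2, Pd(dppf)Cl2 (5 mol %), KOAc, 1,4-dioxane, 90 °C; then 24, K3PO4, H2O (few equiv), Pd(dppf)Cl2 (5 mol %), 90 °C
Reagents that add atoms: bis(pinacolato)diboron, CC1(C)OB(OC1(C)C)B1OC(C)(C)C(C)(C)O1 (its atoms stay in 25 only)
Why: One-pot Miyaura borylation and Suzuki–Miyaura coupling, with boron placed on the less hindered partner (only OMe ortho) and the doubly ortho-substituted ring B entering as the bromide, a dppf catalyst that ignores both C–Cl bonds, a phosphate base mild enough for the pyrone, and a sulfide that, unlike the sulfone, offers no Michael acceptor to base, boron or palladium.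

Step 19
Reactants: 26 seco pyrone vinyl sulfide
Product: 28 seco pyrone vinyl sulfone, via vinyl sulfoxide 27 (not isolated)
Conditions: mCPBA (2.3 equiv), CH2Cl2, 0 °C to rt
Reagents that add atoms: 3-chloroperoxybenzoic acid, OOC(=O)c1cccc(Cl)c1
Why: Chemoselective sulfur oxidation, since the sulfide and then the sulfoxide are far more nucleophilic towards the peracid than the captodative pyrone double bonds, the C9–C10 bond or the emerging electron-poor alkene, so two oxygen transfers should stop at the sulfone.

Step 20
Reactants: 28 seco pyrone vinyl sulfone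
Product: 31 target tri-isopropyl ether, via bridged lactone adduct 29 (not isolated), via sulfonyl cyclohexadiene 30 (not isolated)
Conditions: 1,2-dichlorobenzene (1 mM), 2,6-lutidine (5 equiv), BHT (cat.), 180–200 °C, argon
Reagents that add atoms: none
Why: A thermal normal-electron-demand [4+2] cycloaddition takes place, in which the donor-substituted pyrone (most nucleophilic at its C6, the diene terminus remote from the 3-isopropoxy group) attacks the electrophilic CH2 terminus of the vinyl sulfone (c1–c6) while the alkoxy-bearing C3 closes onto the sulfonyl carbon (c4–c5) to give lactone 29, retro-[4+2] loss of CO2 gives diene 30, and lutidine-assisted elimination of benzenesulfinic acid across c5–c6 gives the arene. The nearest established reaction class is the tethered 2-pyrone/vinyl sulfone cycloaddition whose adduct sheds CO2 and a sulfinic acid, a cascade already proven for arenes embedded in bent cyclophanes. Ring C closes as a six-membered carbocycle through the cycloaddition itself, and the 12-membered ring closes in the bridged (meta) mode because the nine-atom tether links diene terminus c1 to the internal dienophile carbon c5; this happens while c1, c4 and c5 are still sp3, so the bending strain is paid afterwards by aromatisation and irreversible gas loss. The sp3 centres of 29 (c1, c4, c5) and of 30 (c5) are transient and are erased, so no stereocentre remains and the twisted product forms as a racemate. The step needs bridged rather than fused regiochemistry, secured by matching the sulfone-polarised alkene with the alkoxy-polarised diene and by the greater strain of the 11-membered ortho-bridged alternative. It also needs intramolecular rather than intermolecular reaction, secured by millimolar dilution, BHT against radical polymerisation, and a temperature at which the hindered C6–b1 axis rotates so that both rotamers of 28 drain through the productive one.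

Step 21
Reactants: 31 target tri-isopropyl ether
Product: 32 CNP0310669.0 (target)
Conditions: BCl3 (1 M in CH2Cl2, excess), CH2Cl2, −78 to 0 °C; then H2O
Reagents that add atoms: none
Why: Lewis acid ether cleavage, in which BCl3 coordinates each aryl isopropyl ether and chloride removes the secondary alkyl group through a cation-like transition state, whereas the C7 methyl ether has no such pathway and no chelating neighbour and should survive at or below 0 °C, and hydrolysis of the aryl borates frees the three phenols.

**Compound list**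

1 | 5-bromo-2-chlorophenol | Oc1cc(Br)ccc1Cl | starting material
2 | 2-chloro-5-(4,4,5,5-tetramethyl-1,3,2-dioxaborolan-2-yl)phenol | Oc1cc(ccc1Cl)B1OC(C)(C)C(C)(C)O1 | intermediate
3 | 4-bromo-3-methoxybenzaldehyde | COc1cc(C=O)ccc1Br | starting material
4 | 4-bromo-2-iodo-5-methoxybenzaldehyde | COc1cc(C=O)c(I)cc1Br | intermediate
5 | 5-bromo-4'-chloro-3'-hydroxy-4-methoxybiphenyl-2-carbaldehyde | COc1cc(C=O)c(cc1Br)-c1ccc(Cl)c(O)c1 | intermediate
6 | 5-bromo-4'-chloro-2-ethynyl-4-methoxybiphenyl-3'-ol | COc1cc(C#C)c(cc1Br)-c1ccc(Cl)c(O)c1 | intermediate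
7 | 6-bromo-2-chloro-7-methoxyphenanthren-3-ol | COc1cc2ccc3cc(Cl)c(O)cc3c2cc1Br | intermediate
8 | 6-bromo-2-chloro-3-hydroxy-7-methoxyphenanthrene-4-carbaldehyde | COc1cc2ccc3cc(Cl)c(O)c(C=O)c3c2cc1Br | intermediate
9 | 6-bromo-2-chloro-7-methoxy-3-(propan-2-yloxy)phenanthrene-4-carbaldehyde | COc1cc2ccc3cc(Cl)c(OC(C)C)c(C=O)c3c2cc1Br | intermediate
10 | 6-bromo-2-chloro-4-ethynyl-7-methoxy-3-(propan-2-yloxy)phenanthrene | COc1cc2ccc3cc(Cl)c(OC(C)C)c(C#C)c3c2cc1Br | intermediate
11 | 6-bromo-2-chloro-7-methoxy-4-[1-(phenylsulfanyl)ethenyl]-3-(propan-2-yloxy)phenanthrene | COc1cc2ccc3cc(Cl)c(OC(C)C)c(C(=C)Sc4ccccc4)c3c2cc1Br | intermediate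
12 | 2-bromo-3-hydroxybenzaldehyde | O=Cc1cccc(O)c1Br | starting material
13 | 2-bromo-3-(propan-2-yloxy)benzaldehyde | CC(C)Oc1cccc(C=O)c1Br | intermediate
14 | 2-bromo-6-chloro-3-(propan-2-yloxy)benzaldehyde | CC(C)Oc1ccc(Cl)c(C=O)c1Br | intermediate
15 | D-glucono-1,5-lactone | OC[C@H]1OC(=O)[C@H](O)[C@@H](O)[C@@H]1O | starting material
16 | 2,3,4,6-tetra-O-acetyl-D-glucono-1,5-lactone (not isolated) | CC(=O)OC[C@H]1OC(=O)[C@H](OC(C)=O)[C@@H](OC(C)=O)[C@@H]1OC(C)=O | intermediate
17 | 2,4,6-tri-O-acetyl-3-deoxy-D-erythro-hex-2-enono-1,5-lactone (not isolated) | CC(=O)OC[C@H]1OC(=O)C(OC(C)=O)=C[C@@H]1OC(C)=O | intermediate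
18 | 3-acetoxy-6-(acetoxymethyl)-2H-pyran-2-one | CC(=O)OCc1ccc(OC(C)=O)c(=O)o1 | intermediate
19 | 3-hydroxy-6-(hydroxymethyl)-2H-pyran-2-one | OCc1ccc(O)c(=O)o1 | intermediate
20 | 6-(hydroxymethyl)-3-(propan-2-yloxy)-2H-pyran-2-one | CC(C)Oc1ccc(CO)oc1=O | intermediate
21 | {[6-oxo-5-(propan-2-yloxy)-6H-pyran-2-yl]methyl}triphenylphosphonium bromide | [Br-].CC(C)Oc1ccc(C[P+](c2ccccc2)(c2ccccc2)c2ccccc2)oc1=O | intermediate
22 | 3-isopropoxy-6-[(triphenyl-λ5-phosphanylidene)methyl]-2H-pyran-2-one (ylide, not isolated) | CC(C)Oc1ccc(C=P(c2ccccc2)(c2ccccc2)c2ccccc2)oc1=O | intermediate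
23 | 6-[(E)-2-(2-bromo-6-chloro-3-isopropoxyphenyl)ethenyl]-3-isopropoxy-2H-pyran-2-one | CC(C)Oc1ccc(Cl)c(/C=C/c2ccc(OC(C)C)c(=O)o2)c1Br | intermediate
24 | 6-[2-(2-bromo-6-chloro-3-isopropoxyphenyl)ethyl]-3-isopropoxy-2H-pyran-2-one | CC(C)Oc1ccc(Cl)c(CCc2ccc(OC(C)C)c(=O)o2)c1Br | intermediate
25 | pinacol boronate of 11 at C6 (not isolated) | COc1cc2ccc3cc(Cl)c(OC(C)C)c(C(=C)Sc4ccccc4)c3c2cc1B1OC(C)(C)C(C)(C)O1 | intermediate
26 | seco pyrone vinyl sulfide (1-(phenylsulfanyl)ethenyl on C4, ring B on C6, arm ending in 3-isopropoxy-2-pyron-6-yl) | COc1cc2ccc3cc(Cl)c(OC(C)C)c(C(=C)Sc4ccccc4)c3c2cc1-c1c(OC(C)C)ccc(Cl)c1CCc1ccc(OC(C)C)c(=O)o1 | intermediate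
27 | seco pyrone vinyl sulfoxide (racemic at sulfur, not isolated) | COc1cc2ccc3cc(Cl)c(OC(C)C)c(C(=C)S(=O)c4ccccc4)c3c2cc1-c1c(OC(C)C)ccc(Cl)c1CCc1ccc(OC(C)C)c(=O)o1 | intermediate
28 | seco pyrone vinyl sulfone (precursor of the key step) | COc1cc2ccc3cc(Cl)c(OC(C)C)c(C(=C)S(=O)(=O)c4ccccc4)c3c2cc1-c1c(OC(C)C)ccc(Cl)c1CCc1ccc(OC(C)C)c(=O)o1 | intermediate
29 | bridged bicyclic lactone adduct (racemic; transient sp3 centres c1, c4, c5 drawn without descriptors; not isolated) | COc1cc2ccc3cc(Cl)c(OC(C)C)c4c3c2cc1-c5c(OC(C)C)ccc(Cl)c5CCC67C=CC(OC(C)C)(C(=O)O6)C4(S(=O)(=O)c8ccccc8)C7 | intermediate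
30 | macrocyclic 5-(phenylsulfonyl)cyclohexa-1,3-diene after loss of CO2 (racemic at c5, not isolated) | COc1cc2ccc3cc(Cl)c(OC(C)C)c4c3c2cc1-c5c(OC(C)C)ccc(Cl)c5CCC6=CC=C(OC(C)C)C4(S(=O)(=O)c7ccccc7)C6 | intermediate
31 | target tri-isopropyl ether (isopropyl on the oxygens of C3, b2 and c4) | COc1cc2ccc3cc(Cl)c(OC(C)C)c4c3c2cc1-c1c(OC(C)C)ccc(Cl)c1CCc1ccc(OC(C)C)c-4c1 | intermediate
32 | CNP0310669.0 | COc1cc2ccc3cc(Cl)c(O)c4c3c2cc1-c1c(O)ccc(Cl)c1CCc1ccc(O)c-4c1 | target

**Step count**
- Total step count: 21.
- Longest linear sequence: 12 steps (step 1 or 2, steps 3 to 9, steps 18 to 21).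

**Three steps most likely to fail**

**Risk 1, step 20.**
- *What may go wrong.* The pyrone and the vinyl sulfone may not reach bonding distance across the nine-atom tether. The c4–c5 bond joins two fully substituted carbons. Intermolecular cycloaddition, polymerisation of the acceptor or thermal decay of the pyrone could therefore outrun ring closure.
- *Fallback.* It sets out from 11 and 24 and returns at 31. Oxidation of 11 with mCPBA would give 6-bromo-2-chloro-3-isopropoxy-7-methoxy-4-[1-(phenylsulfonyl)ethenyl]phenanthrene F1. Heating F1 with 24 at high concentration in 1,2-dichlorobenzene would run the same cycloaddition and double extrusion between two molecules, with no ring strain to pay, to give the open-chain ring C dibromide F2. The macrocycle would then be closed at the C6–b1 axis by a domino Miyaura borylation and intramolecular Suzuki–Miyaura coupling (B2pin2, Pd(dppf)Cl2, KOAc, then K3PO4, high dilution). This would pass through the C6 monoboronate F3, because the less hindered phenanthrenyl bromide is borylated first, and would deliver 31.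

**Risk 2, step 6.**
- *What may go wrong.* The chlorine lowers the nucleophilicity of the phenolate and the bay hydrogen on C5 crowds C4. Carbon–carbon bond formation inside the magnesium chelate may therefore stall, or stop at hydroxymethylation.
- *Fallback.* It sets out from 7 and returns at 10. Iodination of the phenolate (I2, morpholine, CH2Cl2/MeOH) can only strike C4 and would give 6-bromo-2-chloro-4-iodo-7-methoxyphenanthren-3-ol F4. Etherification with 2-iodopropane and K2CO3 would give the isopropyl ether iodide F5. Sonogashira coupling with trimethylsilylacetylene (Pd(PPh3)2Cl2, CuI, Et3N, 40 °C), which engages C–I long before C–Br, would give the 4-(trimethylsilylethynyl)phenanthrene F6. K2CO3 in MeOH would then release 10.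

**Risk 3, step 18.**
- *What may go wrong.* Oxidative addition into the electron-rich, doubly ortho-substituted ring B bromide may be slow. Protodeboronation of the boronate and base-induced opening of the pyrone would then consume both partners.
- *Fallback.* It sets out from 11 and returns at 26. Bromine–lithium exchange on 11 (n-BuLi, THF, −78 °C) would give the phenanthren-6-yllithium F7, and ZnCl2 would turn it into the phenanthren-6-ylzinc chloride F8. A Negishi coupling with 24 (Pd2(dba)3, RuPhos, THF, 40–60 °C) needs neither base nor water and is the strongest method for crowded biaryls. It should give 26, with the bromide reacting well before either chloride at this temperature.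

Further compounds
F1 | step 20 | 6-bromo-2-chloro-3-isopropoxy-7-methoxy-4-[1-(phenylsulfonyl)ethenyl]phenanthrene | COc1cc2ccc3cc(Cl)c(OC(C)C)c(C(=C)S(=O)(=O)c4ccccc4)c3c2cc1Br
F2 | step 20 | open-chain ring C dibromide: 6-bromo-4-{5-[2-(2-bromo-6-chloro-3-isopropoxyphenyl)ethyl]-2-isopropoxyphenyl}-2-chloro-3-isopropoxy-7-methoxyphenanthrene | COc1cc2ccc3cc(Cl)c(OC(C)C)c(-c4cc(CCc5c(Cl)ccc(OC(C)C)c5Br)ccc4OC(C)C)c3c2cc1Br
F3 | step 20 | C6 monoboronate (pinacol ester) of F2 | COc1cc2ccc3cc(Cl)c(OC(C)C)c(-c4cc(CCc5c(Cl)ccc(OC(C)C)c5Br)ccc4OC(C)C)c3c2cc1B1OC(C)(C)C(C)(C)O1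
F4 | step 6 | 6-bromo-2-chloro-4-iodo-7-methoxyphenanthren-3-ol | COc1cc2ccc3cc(Cl)c(O)c(I)c3c2cc1Br
F5 | step 6 | 6-bromo-2-chloro-4-iodo-7-methoxy-3-(propan-2-yloxy)phenanthrene | COc1cc2ccc3cc(Cl)c(OC(C)C)c(I)c3c2cc1Br
F6 | step 6 | 6-bromo-2-chloro-7-methoxy-3-(propan-2-yloxy)-4-[(trimethylsilyl)ethynyl]phenanthrene | COc1cc2ccc3cc(Cl)c(OC(C)C)c(C#C[Si](C)(C)C)c3c2cc1Br
F7 | step 18 | phenanthren-6-yllithium derived from 11 | COc1cc2ccc3cc(Cl)c(OC(C)C)c(C(=C)Sc4ccccc4)c3c2cc1[Li]
F8 | step 18 | phenanthren-6-ylzinc chloride derived from 11 | COc1cc2ccc3cc(Cl)c(OC(C)C)c(C(=C)Sc4ccccc4)c3c2cc1[Zn]Cl
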